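**Retrosynthetic overview**
- Last disconnection: the dihydrobenzofuran ring (acetal CH, ring oxygen, two carbons of aryl ring D, quaternary carbinol carbon) is cut at its aryl C–quaternary C bond and its O–acetal C bond, together with the flavanone C2–O ketal bond. This leaves 2-prenylresorcinol 19 and the flavone α-keto acetal 17.
- Enabling feature: the ring-D carbon bound to the quaternary carbon is ortho to one OH and para to the other of a C2v-symmetric 2-prenylresorcinol (a C,O-bisnucleophile); the quaternary carbon and the acetal CH are a masked ketone/acetal pair; the flavanone C2 ketal is a flavone C2 that turns electrophilic as a 4-siloxybenzopyrylium ion.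
- Ring order: chroman ring C (Michael addition, the one catalytic stereocentre), then the chromen-4-one ring; in the key step the tetrahydrofuran ketal ring, and last the dihydrobenzofuran ring.
- Fragments: β-diketone 7 (from 2,4-dihydroxyacetophenone and methyl 4-hydroxy-3-iodobenzoate), enal 10 (from 2,4-dihydroxybenzaldehyde), resorcinol 19 (from 2-iodoresorcinol).

Key step: step 16

Abbreviations: prenyl = 3-methylbut-2-en-1-yl; TIPS = triisopropylsilyl; Fl = 4-oxo-6-prenyl-7-(TIPS-oxy)-2-[3-prenyl-4-(TIPS-oxy)phenyl]-4H-chromen-3-yl.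
Assumption: β-diketones (7, 11, 12) and lactols (11, 15) are drawn as one tautomer or anomer mixture, and centres that are erased or reset later (lactol/acetal carbon in 11 and 15–21, carbinol carbon in 14–16) carry no descriptor in the SMILES.

**Route**

Step 1
Reactants: 1 1-(2,4-dihydroxyphenyl)ethanone
Product: 2 1-[2,4-dihydroxy-5-prenylphenyl]ethanone
Conditions: 2-methylbut-3-en-2-ol, BF3·OEt2 (0.3 equiv), dioxane, rt
Reagents that add atoms: 2-methylbut-3-en-2-ol, CC(C)(O)C=C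
Why: Friedel–Crafts C-prenylation should go mainly to C5 (para to the chelated 2-OH, ortho to the 4-OH) because C3 between the two oxygens is more hindered, and the minor 3-isomer is removed by chromatography.

Step 2
Reactants: 2 1-[2,4-dihydroxy-5-prenylphenyl]ethanone
Product: 3 1-[2-hydroxy-5-prenyl-4-(TIPS-oxy)phenyl]ethanone
Conditions: TIPSCl (1.05 equiv), imidazole, DMF, 0 °C → rt
Reagents that add atoms: triisopropylsilyl chloride, CC(C)[Si](Cl)(C(C)C)C(C)C
Why: Silylation should take place only at the 4-OH because the 2-OH is hydrogen-bonded to the acetyl carbonyl.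

Step 3
Reactants: 4 methyl 4-hydroxy-3-iodobenzoate
Product: 5 methyl 4-hydroxy-3-prenylbenzoate
Conditions: prenylboronic acid pinacol ester, Pd(OAc)2 (cat.), biaryl dialkylphosphine ligand (α-selective), K3PO4, THF/H2O, 40 °C
Reagents that add atoms: 4,4,5,5-tetramethyl-2-(3-methylbut-2-en-1-yl)-1,3,2-dioxaborolane, CC(C)=CCB1OC(C)(C)C(C)(C)O1
Why: Suzuki–Miyaura coupling of the aryl iodide with the allylic boronate under α-selective conditions should give the linear prenyl arene.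

Step 4
Reactants: 5 methyl 4-hydroxy-3-prenylbenzoate
Product: 6 methyl 3-prenyl-4-(TIPS-oxy)benzoate
Conditions: TIPSCl, imidazole, DMF, rt
Reagents that add atoms: triisopropylsilyl chloride, CC(C)[Si](Cl)(C(C)C)C(C)C
Why: Standard silylation of a phenol.

Step 5
Reactants: 3 1-[2-hydroxy-5-prenyl-4-(TIPS-oxy)phenyl]ethanone; 6 methyl 3-prenyl-4-(TIPS-oxy)benzoate
Product: 7 1-[2-hydroxy-5-prenyl-4-(TIPS-oxy)phenyl]-3-[3-prenyl-4-(TIPS-oxy)phenyl]propane-1,3-dione
Conditions: LiHMDS (3.3 equiv), THF, −78 → 0 °C; then aq. NH4Cl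
Reagents that add atoms: none
Why: Claisen condensation of the phenoxide/enolate dianion of 3 with the aryl ester should give the β-diketone directly.

Step 6
Reactants: 8 2,4-dihydroxybenzaldehyde
Product: 9 2-hydroxy-4-(TIPS-oxy)benzaldehyde
Conditions: TIPSCl (1.05 equiv), imidazole, CH2Cl2, 0 °C
Reagents that add atoms: triisopropylsilyl chloride, CC(C)[Si](Cl)(C(C)C)C(C)C
Why: The 4-OH is silylated selectively because the 2-OH is hydrogen-bonded to the aldehyde.

Step 7
Reactants: 9 2-hydroxy-4-(TIPS-oxy)benzaldehyde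
Product: 10 (E)-3-[2-hydroxy-4-(TIPS-oxy)phenyl]prop-2-enal
Conditions: (triphenylphosphoranylidene)acetaldehyde, toluene, 80 °C
Reagents that add atoms: (triphenylphosphoranylidene)acetaldehyde, O=CC=P(c1ccccc1)(c1ccccc1)c1ccccc1
Why: Wittig olefination with the stabilised formylmethylene ylide should give the (E)-enal.

Step 8
Reactants: 7 β-diketone; 10 (E)-3-[2-hydroxy-4-(TIPS-oxy)phenyl]prop-2-enal
Product: 11 2-[(4R)-2-hydroxy-7-(TIPS-oxy)chroman-4-yl]-1-[2-hydroxy-5-prenyl-4-(TIPS-oxy)phenyl]-3-[3-prenyl-4-(TIPS-oxy)phenyl]propane-1,3-dione (lactol)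
Conditions: (S)-α,α-diphenylprolinol trimethylsilyl ether (20 mol%), PhCO2H (20 mol%), CH2Cl2, 0 °C → rt
Reagents that add atoms: none
Why: Iminium-catalysed Michael addition of a 1,3-diketone to a 2-hydroxycinnamaldehyde, in which the (S)-catalyst shields the Re face of the (E)-iminium ion so that the diketone adds to the Si face of the β-carbon and sets the benzylic centre (4R), after which the ortho-phenol closes the chroman lactol.

Step 9
Reactants: 11 lactol
Product: 12 2-[(4R)-2-oxo-7-(TIPS-oxy)chroman-4-yl]-1-[2-hydroxy-5-prenyl-4-(TIPS-oxy)phenyl]-3-[3-prenyl-4-(TIPS-oxy)phenyl]propane-1,3-dione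
Conditions: Dess–Martin periodinane (1.2 equiv), CH2Cl2, 0 °C
Reagents that add atoms: none
Why: Dess–Martin oxidation of the lactol to the dihydrocoumarin locks the ring C phenol in the lactone, so only the ring A phenol can cyclise in the next step.

Step 10
Reactants: 12 lactone diketone
Product: 13 (4S)-4-Fl-7-(TIPS-oxy)chroman-2-one
Conditions: TsOH·H2O (10 mol%), toluene, 4 Å MS, 80 °C
Reagents that add atoms: none
Why: Acid-catalysed cyclodehydration of the 2-hydroxyphenyl β-diketone (flavone synthesis) should close the chromen-4-one ring without touching the benzylic stereocentre.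

Step 11
Reactants: 13 flavone lactone
Product: 14 (4S)-3-hydroxy-4-Fl-7-(TIPS-oxy)chroman-2-one
Conditions: LiHMDS (1.2 equiv), THF, −78 °C; then 3-phenyl-2-(phenylsulfonyl)oxaziridine, −78 °C; aq. NH4Cl
Reagents that add atoms: 3-phenyl-2-(phenylsulfonyl)oxaziridine, O=S(=O)(N1OC1c1ccccc1)c1ccccc1
Why: Electrophilic α-hydroxylation of the lactone lithium enolate by the N-sulfonyloxaziridine should occur anti to the C4 substituent, and the new carbinol centre is erased in step 14, so its configuration does not matter.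

Step 12
Reactants: 14 α-hydroxy lactone
Product: 15 (4S)-4-Fl-7-(TIPS-oxy)chromane-2,3-diol
Conditions: DIBAL-H (2.3 equiv), CH2Cl2, −78 °C; Rochelle salt work-up
Reagents that add atoms: none
Why: Low-temperature DIBAL-H reduction of the aryl lactone should stop at the lactol, the vinylogous-ester carbonyl of the flavone being much less electrophilic.

Step 13
Reactants: 15 lactol diol
Product: 16 (4S)-2-methoxy-4-Fl-7-(TIPS-oxy)chroman-3-ol
Conditions: PPTS (cat.), MeOH/CH2Cl2, rt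
Reagents that add atoms: methanol, CO
Why: Acid-catalysed conversion of the lactol into its methyl acetal keeps the aldehyde oxidation level and leaves the secondary alcohol free.

Step 14
Reactants: 16 methyl acetal alcohol
Product: 17 (4S)-2-methoxy-4-Fl-7-(TIPS-oxy)chroman-3-one
Conditions: Dess–Martin periodinane (1.3 equiv), CH2Cl2, 0 °C; used at once
Reagents that add atoms: none
Why: Dess–Martin oxidation should give the α-keto acetal under non-basic conditions that spare the enolisable benzylic centre.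

Step 15
Reactants: 18 2-iodoresorcinol
Product: 19 2-prenylbenzene-1,3-diol
Conditions: prenylboronic acid pinacol ester, Pd(OAc)2 (cat.), biaryl dialkylphosphine ligand (α-selective), K3PO4, THF/H2O, 40 °C
Reagents that add atoms: 4,4,5,5-tetramethyl-2-(3-methylbut-2-en-1-yl)-1,3,2-dioxaborolane, CC(C)=CCB1OC(C)(C)C(C)(C)O1
Why: Suzuki–Miyaura coupling under α-selective conditions should give the linear prenyl arene.

Step 16
Reactants: 17 α-keto acetal; 19 2-prenylbenzene-1,3-diol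
Product: 23 tris-TIPS ether of the target, via tertiary trimethylsilyl ether 20 (not isolated), via ketal silyl enol ether 21 (not isolated), via hexacyclic silyl enol ether 22 (not isolated)
Conditions: 19 (1.5 equiv), TMSOTf (3 equiv), 2,6-di-tert-butyl-4-methylpyridine (3 equiv), CH2Cl2, −78 → 0 °C; then sat. aq. NaHCO3, 0 °C
Reagents that add atoms: none
Why: Proposed new method: TMSOTf is expected first to activate the α-keto acetal carbonyl for Friedel–Crafts hydroxyalkylation by C4 of the C2v-symmetric resorcinol 19 (ortho to one OH, para to the other, C2 blocked by prenyl), the arene entering anti to the pseudo-axial flavonyl group and fixing the quaternary carbon (20), and then to O-silylate the flavone to a 4-siloxyflavylium ion whose C2 is captured by the new tertiary silyl ether oxygen in a 5-exo-trig closure of the tetrahydrofuran ring (21). Allylic (A1,3) strain between the 2-aryl group and the chromanyl substituent on C3 turns the small C–H toward the 2-aryl group, so oxygen should add to the C2 face that gives the natural ketal configuration, and the adduct is held as a silyl enol ether, which makes the ketalisation irreversible. The methyl acetal resists ionisation while it is α to the ketone, so only after the ketone is consumed and the mixture is warmed does it form the aryl oxocarbenium ion, which the ortho-hydroxyl of ring D traps 5-exo-trig to close the dihydrobenzofuran ring last and necessarily cis, the ring fusion setting the acetal centre (22). Bicarbonate work-up should protonate the enol ether from the convex face to give the cis-fused C3–H. The closest known reactions are nucleophile additions to 4-siloxybenzopyrylium ions made from chromones and silyl triflates, Lewis-acid Friedel–Crafts hydroxyalkylation of phenols by activated ketones, and acetal annulations of resorcinols with 1,2-dicarbonyl equivalents. The step needs site selectivity (ketone before acetal, secured by the α-keto deactivation of the acetal) and facial selectivity at C2 (secured by A1,3 strain), and the hindered pyridine buffers free acid to spare the prenyl groups.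

Step 17
Reactants: 23 tris-TIPS ether of the target
Product: 24 target CNP0152008.3
Conditions: TBAF (3.5 equiv), AcOH (3.5 equiv), THF, 0 °C
Reagents that add atoms: none
Why: Buffered fluoride desilylation of the three aryl silyl ethers avoids free phenoxide, so the acid- and base-sensitive ketal/acetal array should survive.

**Compound list**
1 | 1-(2,4-dihydroxyphenyl)ethanone | CC(=O)c1ccc(O)cc1O | starting material
2 | 1-[2,4-dihydroxy-5-prenylphenyl]ethanone | CC(=O)c1cc(CC=C(C)C)c(O)cc1O | intermediate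
3 | 1-[2-hydroxy-5-prenyl-4-(TIPS-oxy)phenyl]ethanone | CC(=O)c1cc(CC=C(C)C)c(O[Si](C(C)C)(C(C)C)C(C)C)cc1O | intermediate
4 | methyl 4-hydroxy-3-iodobenzoate | COC(=O)c1ccc(O)c(I)c1 | starting material
5 | methyl 4-hydroxy-3-prenylbenzoate | COC(=O)c1ccc(O)c(CC=C(C)C)c1 | intermediate
6 | methyl 3-prenyl-4-(TIPS-oxy)benzoate | COC(=O)c1ccc(O[Si](C(C)C)(C(C)C)C(C)C)c(CC=C(C)C)c1 | intermediate
7 | 1-[2-hydroxy-5-prenyl-4-(TIPS-oxy)phenyl]-3-[3-prenyl-4-(TIPS-oxy)phenyl]propane-1,3-dione | CC(C)=CCc1cc(C(=O)CC(=O)c2ccc(O[Si](C(C)C)(C(C)C)C(C)C)c(CC=C(C)C)c2)c(O)cc1O[Si](C(C)C)(C(C)C)C(C)C | intermediate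
8 | 2,4-dihydroxybenzaldehyde | O=Cc1ccc(O)cc1O | starting material
9 | 2-hydroxy-4-(TIPS-oxy)benzaldehyde | O=Cc1ccc(O[Si](C(C)C)(C(C)C)C(C)C)cc1O | intermediate
10 | (E)-3-[2-hydroxy-4-(TIPS-oxy)phenyl]prop-2-enal | O=C/C=C/c1ccc(O[Si](C(C)C)(C(C)C)C(C)C)cc1O | intermediate
11 | 2-[(4R)-2-hydroxy-7-(TIPS-oxy)chroman-4-yl]-1-[2-hydroxy-5-prenyl-4-(TIPS-oxy)phenyl]-3-[3-prenyl-4-(TIPS-oxy)phenyl]propane-1,3-dione (lactol, anomers) | CC(C)=CCc1cc(C(=O)C(C(=O)c2ccc(O[Si](C(C)C)(C(C)C)C(C)C)c(CC=C(C)C)c2)[C@H]2CC(O)Oc3cc(O[Si](C(C)C)(C(C)C)C(C)C)ccc32)c(O)cc1O[Si](C(C)C)(C(C)C)C(C)C | intermediate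
12 | 2-[(4R)-2-oxo-7-(TIPS-oxy)chroman-4-yl]-1-[2-hydroxy-5-prenyl-4-(TIPS-oxy)phenyl]-3-[3-prenyl-4-(TIPS-oxy)phenyl]propane-1,3-dione | CC(C)=CCc1cc(C(=O)C(C(=O)c2ccc(O[Si](C(C)C)(C(C)C)C(C)C)c(CC=C(C)C)c2)[C@H]2CC(=O)Oc3cc(O[Si](C(C)C)(C(C)C)C(C)C)ccc32)c(O)cc1O[Si](C(C)C)(C(C)C)C(C)C | intermediate
13 | (4S)-4-Fl-7-(TIPS-oxy)chroman-2-one | CC(C)=CCc1cc(-c2oc3cc(O[Si](C(C)C)(C(C)C)C(C)C)c(CC=C(C)C)cc3c(=O)c2[C@H]2CC(=O)Oc3cc(O[Si](C(C)C)(C(C)C)C(C)C)ccc32)ccc1O[Si](C(C)C)(C(C)C)C(C)C | intermediate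
14 | (4S)-3-hydroxy-4-Fl-7-(TIPS-oxy)chroman-2-one (C3 epimers, trans expected) | CC(C)=CCc1cc(-c2oc3cc(O[Si](C(C)C)(C(C)C)C(C)C)c(CC=C(C)C)cc3c(=O)c2[C@H]2C(O)C(=O)Oc3cc(O[Si](C(C)C)(C(C)C)C(C)C)ccc32)ccc1O[Si](C(C)C)(C(C)C)C(C)C | intermediate
15 | (4S)-4-Fl-7-(TIPS-oxy)chromane-2,3-diol | CC(C)=CCc1cc(-c2oc3cc(O[Si](C(C)C)(C(C)C)C(C)C)c(CC=C(C)C)cc3c(=O)c2[C@H]2C(O)C(O)Oc3cc(O[Si](C(C)C)(C(C)C)C(C)C)ccc32)ccc1O[Si](C(C)C)(C(C)C)C(C)C | intermediate
16 | (4S)-2-methoxy-4-Fl-7-(TIPS-oxy)chroman-3-ol | CC(C)=CCc1cc(-c2oc3cc(O[Si](C(C)C)(C(C)C)C(C)C)c(CC=C(C)C)cc3c(=O)c2[C@H]2C(O)C(OC)Oc3cc(O[Si](C(C)C)(C(C)C)C(C)C)ccc32)ccc1O[Si](C(C)C)(C(C)C)C(C)C | intermediate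
17 | (4S)-2-methoxy-4-Fl-7-(TIPS-oxy)chroman-3-one | CC(C)=CCc1cc(-c2oc3cc(O[Si](C(C)C)(C(C)C)C(C)C)c(CC=C(C)C)cc3c(=O)c2[C@H]2C(=O)C(OC)Oc3cc(O[Si](C(C)C)(C(C)C)C(C)C)ccc32)ccc1O[Si](C(C)C)(C(C)C)C(C)C | intermediate
18 | 2-iodoresorcinol | Oc1cccc(O)c1I | starting material
19 | 2-prenylbenzene-1,3-diol | CC(C)=CCc1c(O)cccc1O | intermediate
20 | Friedel–Crafts adduct of 17 and 19: 3-(2,4-dihydroxy-3-prenylphenyl)-3-(trimethylsilyloxy) derivative of 17, aryl anti to Fl (phenols shown free) | CC(C)=CCc1cc(-c2oc3cc(O[Si](C(C)C)(C(C)C)C(C)C)c(CC=C(C)C)cc3c(=O)c2[C@H]2[C@](O[Si](C)(C)C)(c3ccc(O)c(CC=C(C)C)c3O)C(OC)Oc3cc(O[Si](C(C)C)(C(C)C)C(C)C)ccc32)ccc1O[Si](C(C)C)(C(C)C)C(C)C | intermediate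
21 | tetrahydrofuran ketal closed (configured as in 24), C4 trimethylsilyl enol ether, dihydrobenzofuran ring still open (methyl acetal, free resorcinol) | CC(C)=CCc1cc([C@@]23Oc4cc(O[Si](C(C)C)(C(C)C)C(C)C)c(CC=C(C)C)cc4C(O[Si](C)(C)C)=C2[C@@H]2c4ccc(O[Si](C(C)C)(C(C)C)C(C)C)cc4OC(OC)[C@]2(c4ccc(O)c(CC=C(C)C)c4O)O3)ccc1O[Si](C(C)C)(C(C)C)C(C)C | intermediate
22 | C4 trimethylsilyl enol ether of 23 (all rings closed) | CC(C)=CCc1cc([C@@]23Oc4cc(O[Si](C(C)C)(C(C)C)C(C)C)c(CC=C(C)C)cc4C(O[Si](C)(C)C)=C2[C@@H]2c4ccc(O[Si](C(C)C)(C(C)C)C(C)C)cc4O[C@H]4Oc5c(ccc(O)c5CC=C(C)C)[C@]42O3)ccc1O[Si](C(C)C)(C(C)C)C(C)C | intermediate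
23 | target with TIPS ethers on the chromanone 7-OH, the 2-aryl 4-OH and the chroman OH (ring D OH free) | CC(C)=CCc1cc([C@@]23Oc4cc(O[Si](C(C)C)(C(C)C)C(C)C)c(CC=C(C)C)cc4C(=O)[C@@H]2[C@@H]2c4ccc(O[Si](C(C)C)(C(C)C)C(C)C)cc4O[C@H]4Oc5c(ccc(O)c5CC=C(C)C)[C@]42O3)ccc1O[Si](C(C)C)(C(C)C)C(C)C | intermediate
24 | CNP0152008.3 | CC(C)=CCc1cc([C@@]23Oc4cc(O)c(CC=C(C)C)cc4C(=O)[C@@H]2[C@@H]2c4ccc(O)cc4O[C@H]4Oc5c(ccc(O)c5CC=C(C)C)[C@]42O3)ccc1O | target

**Totals:** 17 steps; longest linear sequence 12 steps (1, 2, 5, 8–14, 16, 17).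

**Steps most likely to fail**

Step 16 (bears the label). The three bond-forming events may not follow the intended order: the tertiary benzylic silyl ether may ionise and eliminate instead of being captured by the siloxyflavylium ion, facial selectivity at C2 may be poor, or adventitious acid may cyclise prenyl groups. The fallback uses known reactions, sets out from 17 and 19 and returns at 23. Resorcinol 19 is converted into its bis(methoxymethyl) ether F1 (MOMCl, i-Pr2NEt). Directed ortho-lithiation (n-BuLi, TMEDA), transmetalation to cerium and addition to ketone 17 at −78 °C gives the tertiary carbinol F2, the aryl group entering anti to Fl. Conjugate reduction of the flavone with L-Selectride gives the 2,3-trans flavanone F3. DDQ in dry CH2Cl2 over molecular sieves then oxidises the p-silyloxybenzylic ether C2–H and the tertiary hydroxyl traps the cation, giving ketal F4 (oxidative acetal formation of a p-alkoxybenzyl-type ether). HCl in MeOH/THF at 0 °C removes both MOM groups and closes the dihydrobenzofuran acetal, again as the last ring, to give 23. In this variant C3 is set at the enolate protonation, so C2/C3 epimers may have to be separated.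

Step 8. Conjugate addition of a hindered, weakly nucleophilic diaryl diketone to a donor-substituted iminium ion may be slow, and retro-Michael reaction may erode the enantiomeric purity. The fallback sets out from 7 and 9 and returns at 12. Knoevenagel condensation of 9 with diallyl malonate (piperidine, AcOH) gives the allyl coumarin-3-carboxylate F5. A cinchona-squaramide-catalysed Michael addition of 7 to this doubly activated acceptor (catalyst antipode chosen for the same sense at the benzylic carbon) gives F6. Pd(PPh3)4 with morpholine removes the allyl ester with decarboxylation to give lactone 12.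

Step 11. The aryl-lactone enolate may fragment to a ketene phenoxide, or the neighbouring benzylic centre may epimerise under the basic conditions. The fallback sets out from 13 and returns at 16, moving the oxidation to the aldehyde level under amine catalysis. DIBAL-H reduction of 13 at −78 °C gives lactol F7. Enamine-catalysed α-benzoyloxylation of its ring-opened aldehyde (secondary amine catalyst, dibenzoyl peroxide) gives F8. PPTS in MeOH gives the methyl acetal F9, and K2CO3 in MeOH removes the benzoate to give 16.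

Further compounds
F1 | step 16 | 1,3-bis(methoxymethoxy)-2-prenylbenzene | COCOc1cccc(OCOC)c1CC=C(C)C
F2 | step 16 | (4S)-3-[2,4-bis(methoxymethoxy)-3-prenylphenyl]-2-methoxy-4-Fl-7-(TIPS-oxy)chroman-3-ol, aryl anti to Fl | CC(C)=CCc1cc(-c2oc3cc(O[Si](C(C)C)(C(C)C)C(C)C)c(CC=C(C)C)cc3c(=O)c2[C@H]2[C@](O)(c3ccc(OCOC)c(CC=C(C)C)c3OCOC)C(OC)Oc3cc(O[Si](C(C)C)(C(C)C)C(C)C)ccc32)ccc1O[Si](C(C)C)(C(C)C)C(C)C
F3 | step 16 | 2,3-dihydro (2,3-trans flavanone) derivative of F2 | CC(C)=CCc1cc(C2Oc3cc(O[Si](C(C)C)(C(C)C)C(C)C)c(CC=C(C)C)cc3C(=O)C2[C@H]2[C@](O)(c3ccc(OCOC)c(CC=C(C)C)c3OCOC)C(OC)Oc3cc(O[Si](C(C)C)(C(C)C)C(C)C)ccc32)ccc1O[Si](C(C)C)(C(C)C)C(C)C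
F4 | step 16 | tetrahydrofuran ketal of F3 (configured as in 24), dihydrobenzofuran ring open, ring D as bis-MOM ether | CC(C)=CCc1cc([C@@]23Oc4cc(O[Si](C(C)C)(C(C)C)C(C)C)c(CC=C(C)C)cc4C(=O)[C@@H]2[C@@H]2c4ccc(O[Si](C(C)C)(C(C)C)C(C)C)cc4OC(OC)[C@]2(c4ccc(OCOC)c(CC=C(C)C)c4OCOC)O3)ccc1O[Si](C(C)C)(C(C)C)C(C)C
F5 | step 8 | allyl 2-oxo-7-(TIPS-oxy)-2H-chromene-3-carboxylate | C=CCOC(=O)c1cc2ccc(O[Si](C(C)C)(C(C)C)C(C)C)cc2oc1=O
F6 | step 8 | allyl 4-[1,3-diaryl-1,3-dioxopropan-2-yl]-2-oxo-7-(TIPS-oxy)chroman-3-carboxylate (aryl groups as in 12) | CC(C)=CCc1cc(C(=O)C(C(=O)c2ccc(O[Si](C(C)C)(C(C)C)C(C)C)c(CC=C(C)C)c2)[C@H]2C(C(=O)OCC=C)C(=O)Oc3cc(O[Si](C(C)C)(C(C)C)C(C)C)ccc32)c(O)cc1O[Si](C(C)C)(C(C)C)C(C)C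
F7 | step 11 | (4S)-4-Fl-7-(TIPS-oxy)chroman-2-ol | CC(C)=CCc1cc(-c2oc3cc(O[Si](C(C)C)(C(C)C)C(C)C)c(CC=C(C)C)cc3c(=O)c2[C@H]2CC(O)Oc3cc(O[Si](C(C)C)(C(C)C)C(C)C)ccc32)ccc1O[Si](C(C)C)(C(C)C)C(C)C
F8 | step 11 | (4S)-3-benzoyloxy-4-Fl-7-(TIPS-oxy)chroman-2-ol | CC(C)=CCc1cc(-c2oc3cc(O[Si](C(C)C)(C(C)C)C(C)C)c(CC=C(C)C)cc3c(=O)c2[C@H]2C(OC(=O)c3ccccc3)C(O)Oc3cc(O[Si](C(C)C)(C(C)C)C(C)C)ccc32)ccc1O[Si](C(C)C)(C(C)C)C(C)C
F9 | step 11 | (4S)-3-benzoyloxy-2-methoxy-4-Fl-7-(TIPS-oxy)chroman | CC(C)=CCc1cc(-c2oc3cc(O[Si](C(C)C)(C(C)C)C(C)C)c(CC=C(C)C)cc3c(=O)c2[C@H]2C(OC(=O)c3ccccc3)C(OC)Oc3cc(O[Si](C(C)C)(C(C)C)C(C)C)ccc32)ccc1O[Si](C(C)C)(C(C)C)C(C)C
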